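## Retrosynthetic overview

1. Ring A is the ring that ends as the 3,5-dibromo-2-methoxyphenoxy unit (C1 bears O, C6 bears the aryloxy oxygen, C2 and C4 the bromines). Ring B is the phenol ring of the target (C1' ether oxygen, C2' OMe, C6' OH, C3' and C5' bromines).
2. Target 19 comes from MOM removal, O-methylation of the ring A hydroxyl and fourfold bromination of 2-aryloxyphenol 16. The free C1–OH steers bromine to C2 and C4. The C2' and C6' ether oxygens steer it to C3' and C5'.
3. The strategy rests on one feature: without its bromines, ring A is a catechol monoaryl ether, with O on C1 next to the aryloxy group on C6 and C2–C5 all CH. C5, C6, C1 and C2 therefore map onto an aryloxyacetone-derived 1-amino-2-aryloxy-3-siloxy diene 11, and C3 and C4 onto phenyl vinyl sulfoxide 12 as an ethyne equivalent. The Diels–Alder reaction forms C2–C3 and C4–C5, and aromatisation follows.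
4. Diene 11 comes from enaminone 9, which comes from aryloxyacetone 7, made from phenol 5 and chloroacetone 6. The crowded ring B oxygen is only ever alkylated, never arylated. Phenol 5 comes from 3-methoxyphenol 1 by MOM protection and lithiation between the two oxygens, then borylation and oxidation.
5. Ring order: ring B is bought; ring A is the only ring made (step 6).

Key step: step 6

Assumption: intermediates 13 and 14 are drawn with the sulfinyl carbon bonded to the former amino carbon, the usual orientation for 1-amino-3-siloxy dienes, and are diastereomer mixtures. The other orientation would converge on the same phenol 16.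

## Route

Step 1
Reactants: 1 3-methoxyphenol
Product: 2 1-methoxy-3-(methoxymethoxy)benzene
Conditions: MOMCl, K2CO3, DMF, 0 °C to rt
Reagents that add atoms: chloromethyl methyl ether, COCCl
Why: Williamson-type O-alkylation of the phenoxide by the reactive α-chloro ether gives the MOM acetal, which protects the later ring B hydroxyl and acts as a strong directing group for step 2.

Step 2
Reactants: 2 1-methoxy-3-(methoxymethoxy)benzene
Product: 5 2-methoxy-6-(methoxymethoxy)phenol, via aryllithium 3 (not isolated), via dimethyl arylboronate 4 (not isolated)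
Conditions: n-BuLi, THF, 0 °C; B(OMe)3, –78 °C to rt; then 30% H2O2, aq NaOH, 0 °C to rt; NH4Cl work-up
Reagents that add atoms: hydrogen peroxide, OO (the phenol oxygen of 5); n-butyllithium, [Li]CCCC (lithium of 3 only); trimethyl borate, COB(OC)OC (boron and methoxy groups of 4 only)
Why: Directed ortho-metalation should occur at the carbon flanked by both OMe and OMOM, since both coordinate lithium, and borate trapping followed by hydroperoxide oxidation (1,2-aryl shift from boron to oxygen) turns the C–Li bond into C–OH.

Step 3
Reactants: 5 2-methoxy-6-(methoxymethoxy)phenol; 6 chloroacetone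
Product: 7 1-[2-methoxy-6-(methoxymethoxy)phenoxy]propan-2-one
Conditions: K2CO3, KI (cat.), acetone, reflux
Reagents that add atoms: none
Why: Williamson ether synthesis by SN2 at the primary α-halo ketone (Finkelstein-assisted by iodide), which tolerates the two ortho substituents of the phenoxide.

Step 4
Reactants: 7 1-[2-methoxy-6-(methoxymethoxy)phenoxy]propan-2-one; 8 N,N-dimethylformamide dimethyl acetal
Product: 9 (3Z)-4-(dimethylamino)-3-[2-methoxy-6-(methoxymethoxy)phenoxy]but-3-en-2-one
Conditions: neat 8 (excess), 100 °C, MeOH distilled off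
Reagents that add atoms: none
Why: Formamide-acetal condensation (enaminone formation) should take place at the more acidic methylene activated by both the carbonyl and the aryloxy group, and the push–pull alkene equilibrates to the isomer with the amino group anti to the acetyl group.

Step 5
Reactants: 9 (3Z)-4-(dimethylamino)-3-[2-methoxy-6-(methoxymethoxy)phenoxy]but-3-en-2-one
Product: 11 (1Z)-3-(tert-butyldimethylsilyloxy)-1-(dimethylamino)-2-[2-methoxy-6-(methoxymethoxy)phenoxy]buta-1,3-diene, via potassium dienolate 10 (not isolated)
Conditions: KN(SiMe3)2, THF, –78 °C; TBSCl, –78 °C to rt; salts removed by filtration in pentane under argon, used crude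
Reagents that add atoms: tert-butyldimethylsilyl chloride, CC(C)(C)[Si](C)(C)Cl; potassium bis(trimethylsilyl)amide, C[Si](C)(C)[N-][Si](C)(C)C.[K+] (potassium of 10 only)
Why: The acetyl methyl group is the only enolisable position of the vinylogous amide, so kinetic deprotonation and O-silylation (silyl enol ether formation, the standard entry to 1-amino-3-siloxybutadienes) should give the cross-conjugated diene with the enamine geometry unchanged.

Step 6
Reactants: 11 (1Z)-3-(tert-butyldimethylsilyloxy)-1-(dimethylamino)-2-[2-methoxy-6-(methoxymethoxy)phenoxy]buta-1,3-diene; 12 phenyl vinyl sulfoxide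
Product: 16 2-[2-methoxy-6-(methoxymethoxy)phenoxy]phenol, via cycloadduct 13 (not isolated), via sulfinyl enone 14 (not isolated), via dienone 15 (not isolated)
Conditions: 12 (2.5 equiv), PhMe (2 M), 60 °C; then 0.1 M aq HCl, THF, 0 °C, short contact; organic phase then heated in PhMe, 100 °C
Reagents that add atoms: none
Why: The diene is made electron-rich by the amino group on C5 and the siloxy group on C1 and can reach the s-cis form because the amino group is anti to the siloxy-bearing carbon, so it should add suprafacially to the electron-poor alkene of 12 in a concerted normal-demand (4+2) cycloaddition that forms C2–C3 and C4–C5 and closes six-membered ring A by an intermolecular two-bond annulation. The closest known reaction type is the Diels–Alder reaction of 1-amino-3-siloxy and 1-methoxy-3-siloxy butadienes with vinyl sulfoxides as ethyne equivalents, applied here to a diene that carries an additional 2-aryloxy group. Cold dilute acid protonates nitrogen, the silyl enol ether pushes out dimethylamine and desilylation leaves enone 14. On heating, syn elimination of benzenesulfenic acid can only take a hydrogen from the ring CH2 beside the sulfinyl carbon, because the other neighbour is now a vinyl CH, and the resulting dienone 15 tautomerises to phenol 16. No stereocentre survives, so all diastereomers of 13 and 14 converge, and the orientation of the dienophile is irrelevant because both of its carbons end as aromatic CH. The selectivity needed is chemoselectivity: the acid is kept cold and dilute so that the aryl MOM acetal and the enol aryl ether are not hydrolysed, and amine loss is completed before heating so that the sulfoxide cannot eliminate toward the amino-bearing carbon.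

Step 7
Reactants: 16 2-[2-methoxy-6-(methoxymethoxy)phenoxy]phenol
Product: 17 2,4-dibromo-6-[3,5-dibromo-2-methoxy-6-(methoxymethoxy)phenoxy]phenol
Conditions: NBS (4.2 equiv), DMF, 0 °C to rt, dark; Na2S2O3 work-up
Reagents that add atoms: N-bromosuccinimide, O=C1CCC(=O)N1Br
Why: Electrophilic aromatic bromination should be steered on ring A by the free hydroxyl to the ortho C2 and para C4 positions, and on ring B to C3' and C5', each of which is ortho to one ether oxygen and para to the other, while C4' is meta to both; the non-acidic medium should leave the MOM group intact.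

Step 8
Reactants: 17 2,4-dibromo-6-[3,5-dibromo-2-methoxy-6-(methoxymethoxy)phenoxy]phenol
Product: 18 1,5-dibromo-3-[3,5-dibromo-2-methoxy-6-(methoxymethoxy)phenoxy]-2-methoxybenzene
Conditions: MeI, K2CO3, DMF, rt
Reagents that add atoms: iodomethane, CI
Why: Williamson O-methylation of the only free hydroxyl, an acidic dibromophenol, while the ring B oxygen remains masked as the MOM ether.

Step 9
Reactants: 18 1,5-dibromo-3-[3,5-dibromo-2-methoxy-6-(methoxymethoxy)phenoxy]-2-methoxybenzene
Product: 19 4,6-dibromo-2-(3,5-dibromo-2-methoxyphenoxy)-3-methoxyphenol (CNP0017935.0)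
Conditions: 3 M HCl in MeOH, rt to 40 °C
Reagents that add atoms: none
Why: Acid-catalysed methanolysis of the MOM acetal (acetal exchange) frees the ring B phenol, while aryl methyl ethers, the diaryl ether and the aryl bromides are inert under these conditions.

## Compound list

1 | 3-methoxyphenol | COc1cccc(O)c1 | starting material
2 | 1-methoxy-3-(methoxymethoxy)benzene | COCOc1cccc(OC)c1 | intermediate
3 | [2-methoxy-6-(methoxymethoxy)phenyl]lithium | [Li]c1c(OC)cccc1OCOC | intermediate
4 | dimethyl [2-methoxy-6-(methoxymethoxy)phenyl]boronate | COB(OC)c1c(OC)cccc1OCOC | intermediate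
5 | 2-methoxy-6-(methoxymethoxy)phenol | Oc1c(OC)cccc1OCOC | intermediate
6 | chloroacetone | CC(=O)CCl | starting material
7 | 1-[2-methoxy-6-(methoxymethoxy)phenoxy]propan-2-one | CC(=O)COc1c(OC)cccc1OCOC | intermediate
8 | N,N-dimethylformamide dimethyl acetal | COC(OC)N(C)C | starting material
9 | (3Z)-4-(dimethylamino)-3-[2-methoxy-6-(methoxymethoxy)phenoxy]but-3-en-2-one | CN(C)/C=C(\Oc1c(OC)cccc1OCOC)C(C)=O | intermediate
10 | potassium (3Z)-4-(dimethylamino)-3-[2-methoxy-6-(methoxymethoxy)phenoxy]buta-1,3-dien-2-olate | CN(C)/C=C(\Oc1c(OC)cccc1OCOC)C(=C)[O-].[K+] | intermediate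
11 | (1Z)-3-(tert-butyldimethylsilyloxy)-1-(dimethylamino)-2-[2-methoxy-6-(methoxymethoxy)phenoxy]buta-1,3-diene (amino group anti to C3) | CN(C)/C=C(\Oc1c(OC)cccc1OCOC)C(=C)O[Si](C)(C)C(C)(C)C | intermediate
12 | phenyl vinyl sulfoxide | C=CS(=O)c1ccccc1 | starting material
13 | tert-butyl{[3-(dimethylamino)-2-[2-methoxy-6-(methoxymethoxy)phenoxy]-4-(phenylsulfinyl)cyclohex-1-en-1-yl]oxy}dimethylsilane (diastereomer mixture) | CN(C)C1C(S(=O)c2ccccc2)CCC(O[Si](C)(C)C(C)(C)C)=C1Oc3c(OC)cccc3OCOC | intermediate
14 | 2-[2-methoxy-6-(methoxymethoxy)phenoxy]-4-(phenylsulfinyl)cyclohex-2-en-1-one (diastereomer mixture) | O=C1CCC(S(=O)c2ccccc2)C=C1Oc3c(OC)cccc3OCOC | intermediate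
15 | 2-[2-methoxy-6-(methoxymethoxy)phenoxy]cyclohexa-2,4-dien-1-one | O=C1CC=CC=C1Oc2c(OC)cccc2OCOC | intermediate
16 | 2-[2-methoxy-6-(methoxymethoxy)phenoxy]phenol | Oc1ccccc1Oc1c(OC)cccc1OCOC | intermediate
17 | 2,4-dibromo-6-[3,5-dibromo-2-methoxy-6-(methoxymethoxy)phenoxy]phenol | Oc1c(Br)cc(Br)cc1Oc1c(OC)c(Br)cc(Br)c1OCOC | intermediate
18 | 1,5-dibromo-3-[3,5-dibromo-2-methoxy-6-(methoxymethoxy)phenoxy]-2-methoxybenzene | COc1c(Br)cc(Br)cc1Oc1c(OC)c(Br)cc(Br)c1OCOC | intermediate
19 | 4,6-dibromo-2-(3,5-dibromo-2-methoxyphenoxy)-3-methoxyphenol | COc1c(Br)cc(Br)cc1Oc1c(O)c(Br)cc(Br)c1OC | target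

## Step count and risks

Total step count: 9. Longest linear sequence: 9 steps, from 3-methoxyphenol 1.

Steps most likely to fail:

1. Step 6. The vinyl sulfoxide is a weak dienophile and the diene is crowded at C6, so cycloaddition may be slower than hydrolysis or oligomerisation of the diene. In the acid stage the enol aryl ether could be hydrolysed in competition with amine loss. In the thermal stage the released sulfenic acid could sulfenylate the electron-rich product. Fallback, from 5 back to 16: nucleophilic aromatic substitution of 2-fluorobenzaldehyde by the phenoxide of 5 (K2CO3, DMF, 130 °C) should give 2-[2-methoxy-6-(methoxymethoxy)phenoxy]benzaldehyde F1. Baeyer–Villiger oxidation (mCPBA, NaHCO3, CH2Cl2) with migration of the oxygenated aryl group should give 2-[2-methoxy-6-(methoxymethoxy)phenoxy]phenyl formate F2. Methanolysis (K2CO3, MeOH, rt) then delivers phenol 16, and the route continues at step 7.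

2. Step 7. After the first bromine enters ring B, the C2' methoxy group is flanked on both sides and twisted out of conjugation, so the second ring B bromination may stall. Forcing it risks acid-induced loss of the MOM group and a mixture of bromination levels. Fallback, from 16 to target 19: only three equivalents of NBS (DMF, 0 °C) are used to give 2,4-dibromo-6-[3-bromo-2-methoxy-6-(methoxymethoxy)phenoxy]phenol F3. O-Methylation (MeI, K2CO3, DMF) gives 1,5-dibromo-3-[3-bromo-2-methoxy-6-(methoxymethoxy)phenoxy]-2-methoxybenzene F4. MOM removal (HCl, MeOH) gives 4-bromo-2-(3,5-dibromo-2-methoxyphenoxy)-3-methoxyphenol F5. The last bromine is then placed ortho to the freed ring B hydroxyl (NBS, 1.05 equiv, MeCN, 0 °C), giving 19; ring A, now a dibromoanisole, should not react.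

3. Step 5. The aminosiloxy diene cannot be distilled, and the silyl dienol ether and enamine may hydrolyse during salt removal and transfer. Fallback, from 9 back to 14: the potassium dienolate 10 is silylated with triisopropylsilyl chloride (THF, –78 °C to rt) to give the more robust (1Z)-1-(dimethylamino)-2-[2-methoxy-6-(methoxymethoxy)phenoxy]-3-(triisopropylsilyloxy)buta-1,3-diene F6, which should tolerate filtration through basic alumina. Cycloaddition with 12 (PhMe, 60 °C) gives {[3-(dimethylamino)-2-[2-methoxy-6-(methoxymethoxy)phenoxy]-4-(phenylsulfinyl)cyclohex-1-en-1-yl]oxy}triisopropylsilane F7. Fluoride unmasking (HF·pyridine, THF, 0 °C) replaces the aqueous acid and gives sulfinyl enone 14, which is heated as in step 6.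

Further compounds
F1 | step 6 | 2-[2-methoxy-6-(methoxymethoxy)phenoxy]benzaldehyde | O=Cc1ccccc1Oc1c(OC)cccc1OCOC
F2 | step 6 | 2-[2-methoxy-6-(methoxymethoxy)phenoxy]phenyl formate | O=COc1ccccc1Oc1c(OC)cccc1OCOC
F3 | step 7 | 2,4-dibromo-6-[3-bromo-2-methoxy-6-(methoxymethoxy)phenoxy]phenol | Oc1c(Br)cc(Br)cc1Oc1c(OC)c(Br)ccc1OCOC
F4 | step 7 | 1,5-dibromo-3-[3-bromo-2-methoxy-6-(methoxymethoxy)phenoxy]-2-methoxybenzene | COc1c(Br)cc(Br)cc1Oc1c(OC)c(Br)ccc1OCOC
F5 | step 7 | 4-bromo-2-(3,5-dibromo-2-methoxyphenoxy)-3-methoxyphenol | COc1c(Br)cc(Br)cc1Oc1c(OC)c(Br)ccc1O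
F6 | step 5 | (1Z)-1-(dimethylamino)-2-[2-methoxy-6-(methoxymethoxy)phenoxy]-3-(triisopropylsilyloxy)buta-1,3-diene | CN(C)/C=C(\Oc1c(OC)cccc1OCOC)C(=C)O[Si](C(C)C)(C(C)C)C(C)C
F7 | step 5 | {[3-(dimethylamino)-2-[2-methoxy-6-(methoxymethoxy)phenoxy]-4-(phenylsulfinyl)cyclohex-1-en-1-yl]oxy}triisopropylsilane (diastereomer mixture) | CN(C)C1C(S(=O)c2ccccc2)CCC(O[Si](C(C)C)(C(C)C)C(C)C)=C1Oc3c(OC)cccc3OCOC
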